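**Strategy**

The route rests on disconnecting the bond between the two spiro carbons: C2 of ring A, flanked by both carbonyls, and the quaternary pinane carbon, which carries ring A on the face of the CMe2 bridge. That pinane carbon sits 1,3 to a ring CH2 that is the carbonyl carbon of nopinone, so an oxygen placed there on the bridge face can hand ring A over by a Claisen rearrangement, which forms the bond and the hindered quaternary centre in one operation. The precursor is the enol ether of the ring A dione with a cis 4-homoprenyl pinenol; ring B is closed afterwards by a radical 5-exo cyclisation.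

Key step: step 13

Remark: pinane atoms are numbered as in nopinone (C2 the carbonyl carbon, C4 the carbon that becomes the spiro centre, C6 the CMe2 bridge); cyclic 1,3-diones are written as diketo tautomers although largely enolised, and the ring A chloride and allyl enol ether are written as the linearly conjugated regioisomers, the cross-conjugated ones converging on the same rearrangement product.

**Route**

Step 1
Reactants: 1 (1R,5S)-(+)-nopinone
Product: 2 nopinone trimethylsilyl enol ether (6,6-dimethyl-2-trimethylsilyloxybicyclo[3.1.1]hept-2-ene, bridgeheads as in 1)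
Conditions: LiN(i-Pr)2, THF, −78 °C; then TMSCl, −78 °C → rt
Reagents that add atoms: chlorotrimethylsilane, C[Si](C)(C)Cl
Why: Enolate formation and O-silylation (silyl enol ether synthesis) can occur only towards C3, because the bridgehead C1–H cannot enolise.

Step 2
Reactants: 2 nopinone trimethylsilyl enol ether
Product: 3 (+)-apoverbenone (6,6-dimethylbicyclo[3.1.1]hept-3-en-2-one, bridgeheads as in 1)
Conditions: Pd(OAc)2 (10 mol%), O2 (1 atm), DMSO, 40 °C
Reagents that add atoms: none
Why: Saegusa–Ito oxidation, in which palladation at C3 is followed by syn β-hydride elimination of the C4 hydrogen that is still available on the open face.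

Step 3
Reactants: 3 (+)-apoverbenone; 4 5-bromo-2-methylpent-2-ene
Product: 6 trimethylsilyl enol ether of 4-(4-methylpent-3-enyl)nopinone (chain at C4 anti to the CMe2 bridge), via homoprenylmagnesium bromide 5 (not isolated)
Conditions: 4, Mg, THF, 40 °C; then 3, CuBr·SMe2 (10 mol%), TMSCl, THF, −78 → −30 °C; Et3N, pentane work-up
Reagents that add atoms: chlorotrimethylsilane, C[Si](C)(C)Cl
Why: Copper-catalysed 1,4-addition of the Grignard reagent, accelerated and trapped by TMSCl, should deliver the chain to C4 from the face opposite the CMe2 bridge, a stereocentre that the next step erases.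

Step 4
Reactants: 6 trimethylsilyl enol ether of 4-(4-methylpent-3-enyl)nopinone
Product: 7 4-(4-methylpent-3-enyl)apoverbenone (6,6-dimethyl-4-(4-methylpent-3-enyl)bicyclo[3.1.1]hept-3-en-2-one)
Conditions: IBX, 4-methoxypyridine N-oxide, DMSO, rt
Reagents that add atoms: none
Why: IBX dehydrogenation of the silyl enol ether is chosen because the remaining C4 hydrogen lies on the CMe2-bridge face, where a syn β-hydride elimination from palladium bound on the open face cannot reach it, whereas the oxygen-bound hypervalent iodine oxidant has no such requirement.

Step 5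
Reactants: 7 4-(4-methylpent-3-enyl)apoverbenone
Product: 8 cis allylic alcohol (6,6-dimethyl-4-(4-methylpent-3-enyl)bicyclo[3.1.1]hept-3-en-2-ol, hydroxyl on the CMe2-bridge face)
Conditions: NaBH4, CeCl3·7H2O, MeOH, −20 °C
Reagents that add atoms: none
Why: Luche 1,2-reduction, in which hydride attacks the carbonyl from the face opposite the CMe2 bridge as in the reduction of verbenone to cis-verbenol, should set the carbinol centre with the hydroxyl on the bridge face.

Step 6
Reactants: 9 2,4,6-trihydroxytoluene
Product: 10 1-(2,4,6-trihydroxy-3-methylphenyl)ethan-1-one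
Conditions: AcCl, AlCl3, PhNO2–CH2Cl2, 0 °C → rt; then aq. HCl
Reagents that add atoms: acetyl chloride, CC(=O)Cl
Why: Friedel–Crafts C-acylation of the electron-rich ring stops after one acetyl group, which blocks the carbon that becomes the spiro carbon of ring A.

Step 7
Reactants: 10 1-(2,4,6-trihydroxy-3-methylphenyl)ethan-1-one
Product: 11 2-acetyl-3,5-dihydroxy-4,6,6-trimethylcyclohexa-2,4-dien-1-one
Conditions: MeI (2.1 equiv), NaOMe, MeOH, 0 °C → rt; then aq. HCl
Reagents that add atoms: iodomethane, CI
Why: Dearomatising C-methylation of the polyphenolate puts the first methyl on the free ring CH and the second on one of the two then equivalent methyl-bearing carbons, so a single gem-dimethyl triketone should result while the acetyl-bearing carbon stays blocked.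

Step 8
Reactants: 11 2-acetyl-3,5-dihydroxy-4,6,6-trimethylcyclohexa-2,4-dien-1-one
Product: 12 2-acetyl-3-hydroxy-5-methoxy-4,6,6-trimethylcyclohexa-2,4-dien-1-one
Conditions: TMSCHN2, PhMe–MeOH (4:1), 0 °C
Reagents that add atoms: (trimethylsilyl)diazomethane, C[Si](C)(C)C=[N+]=[N-]
Why: Diazoalkane O-methylation should take the only non-chelated vinylogous acid hydroxyl, the one between CMe2 and CMe, because the two oxygens next to the acetyl group are held in the hydrogen-bonded β-triketone enol.

Step 9
Reactants: 12 2-acetyl-3-hydroxy-5-methoxy-4,6,6-trimethylcyclohexa-2,4-dien-1-one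
Product: 14 2-chloro-5-methoxy-4,6,6-trimethylcyclohex-4-ene-1,3-dione, via 2-acetyl-2-chloro triketone 13 (not isolated)
Conditions: NCS, Et3N, CH2Cl2, 0 °C; then MeOH, rt
Reagents that add atoms: N-chlorosuccinimide, O=C1CCC(=O)N1Cl
Why: α-Chlorination of the triketone enolate makes the acetyl-bearing carbon non-enolisable, so methanol should cleave the acetyl group by retro-Claisen fragmentation (deacylative halogenation) under mild basic conditions that keep the methyl enol ether, which hot aqueous acid deacetylation would hydrolyse.

Step 10
Reactants: 14 2-chloro-5-methoxy-4,6,6-trimethylcyclohex-4-ene-1,3-dione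
Product: 15 5-methoxy-4,6,6-trimethylcyclohex-4-ene-1,3-dione
Conditions: Zn dust, AcOH, rt
Reagents that add atoms: none
Why: Reductive dehalogenation of the α-chloro-1,3-dione through its zinc enolate should free the ring A C2–H2 group without touching the vinylogous ester.

Step 11
Reactants: 15 5-methoxy-4,6,6-trimethylcyclohex-4-ene-1,3-dione
Product: 16 3-chloro-5-methoxy-4,6,6-trimethylcyclohexa-2,4-dien-1-one
Conditions: (COCl)2 (1.1 equiv), CH2Cl2, 0 °C → rt
Reagents that add atoms: oxalyl chloride, O=C(Cl)C(=O)Cl
Why: Vinylogous acid chloride formation from the enol of a cyclic 1,3-dione, with near-stoichiometric reagent at low temperature to spare the hindered methyl enol ether.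

Step 12
Reactants: 8 cis allylic alcohol; 16 3-chloro-5-methoxy-4,6,6-trimethylcyclohexa-2,4-dien-1-one
Product: 18 allyl enol ether (5-methoxy-4,6,6-trimethyl-3-pinenyloxycyclohexa-2,4-dien-1-one with the ether oxygen on the CMe2-bridge face of pinene C2), via potassium alkoxide 17 (not isolated)
Conditions: 8, KH, THF, 0 °C; then 16, −20 °C → rt
Reagents that add atoms: none
Why: Addition–elimination of the alkoxide at the chlorine-bearing carbon of the β-chloro dienone forms the enol ether without touching the carbinol C–O bond, so its configuration is retained and the ionisation that acid-catalysed etherification of this allylic alcohol would cause is avoided.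

Step 13
Reactants: 18 allyl enol ether
Product: 19 5-methoxy-4,6,6-trimethyl-2-pinenylcyclohex-4-ene-1,3-dione (ring A C2 bonded to quaternary pinene C4 on the CMe2-bridge face, homoprenyl chain on the other face, ring alkene now at pinene C2=C3, ring A C2–H epimerisable)
Conditions: i-Pr2NEt (1 equiv), PhMe, 160 °C, sealed tube
Reagents that add atoms: none
Why: Concerted, suprafacial [3,3] sigmatropic shift in which ring A C2, the enol ether carbon, the oxygen, the carbinol carbon (pinene C2) and the ring alkene C3=C4 reorganise so that the allylic C–O bond breaks as the bond between ring A C2 and pinene C4, the two future spiro carbons, forms. The closest known reaction type is the thermal Claisen rearrangement of 3-allyloxy enones, the allyl enol ethers of cyclic 1,3-diones, to 2-allyl-1,3-diones with chirality transfer from a ring allylic C–O bond. No ring closes; the step joins the two fragments through carbon and leaves the chain alkene within 5-exo reach of ring A C2. The one new stereocentre, quaternary pinene C4, is controlled by the carbinol configuration set in step 5, because the allyl unit is locked in the bicycle and the new bond can form only on the face the oxygen leaves, the CMe2-bridge face that no outside reagent reaches. The step needs this facial selectivity, which holds as long as the concerted path outruns ionisation to an allyl cation and dione anion pair; the non-polar medium and the amine, which neutralises the acidic dione as it forms, are there to prevent acid-promoted ionisation. Tautomerisation of the 2-alkyl-1,3-dione product makes the shift irreversible, and either enol ether regioisomer would give the same compound.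

Step 14
Reactants: 19 2-pinenyl ring A dione
Product: 20 dispiro diene (ring B closed, isopropenyl on the CH next to the ring A spiro carbon, pinene ring alkene retained, configuration as in 21)
Conditions: Mn(OAc)3·2H2O (2.2 equiv), Cu(OAc)2·H2O (1 equiv), AcOH, 40 °C
Reagents that add atoms: none
Why: Mn(OAc)3-based oxidative radical cyclisation, in which the ring A C2 radical closes 5-exo on the trisubstituted alkene and Cu(OAc)2 oxidises the resulting tertiary radical to the isopropenyl group, should set the ring A spiro carbon and the CH centre together under substrate control, the new side-chain carbon lying beside the vinylic CH of the pinene ring instead of the bridgehead CH and the CMe2 flank of ring A turned away from it.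

Step 15
Reactants: 20 dispiro diene
Product: 21 CNP0307059.1 (target)
Conditions: H2 (5 bar), RhCl(PPh3)3 (10 mol%), PhH–EtOH (1:1), 40 °C
Reagents that add atoms: none
Why: Homogeneous hydrogenation with RhCl(PPh3)3 should saturate the isopropenyl group and the cis-disubstituted ring alkene without double-bond migration, so the CH(isopropyl) centre is not scrambled, the tetrasubstituted enol ether alkene is left alone and no new stereocentre is formed.

**Compound list**

1 | (1R,5S)-(+)-nopinone | C1CC(=O)[C@@H]2C[C@H]1C2(C)C | starting material
2 | nopinone trimethylsilyl enol ether | C1C=C(O[Si](C)(C)C)[C@@H]2C[C@H]1C2(C)C | intermediate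
3 | (+)-apoverbenone | C1=CC(=O)[C@@H]2C[C@H]1C2(C)C | intermediate
4 | 5-bromo-2-methylpent-2-ene | CC(C)=CCCBr | starting material
5 | (4-methylpent-3-enyl)magnesium bromide | CC(C)=CCC[Mg]Br | intermediate
6 | trimethylsilyl enol ether of 4-(4-methylpent-3-enyl)nopinone, chain anti to the CMe2 bridge | CC(C)=CCC[C@@H]1C=C(O[Si](C)(C)C)[C@@H]2C[C@H]1C2(C)C | intermediate
7 | 4-(4-methylpent-3-enyl)apoverbenone | CC(C)=CCCC1=CC(=O)[C@@H]2C[C@H]1C2(C)C | intermediate
8 | cis allylic alcohol, hydroxyl on the CMe2-bridge face | CC(C)=CCCC1=C[C@@H](O)[C@@H]2C[C@H]1C2(C)C | intermediate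
9 | 2,4,6-trihydroxytoluene | Cc1c(O)cc(O)cc1O | starting material
10 | 1-(2,4,6-trihydroxy-3-methylphenyl)ethan-1-one | CC(=O)c1c(O)cc(O)c(C)c1O | intermediate
11 | 2-acetyl-3,5-dihydroxy-4,6,6-trimethylcyclohexa-2,4-dien-1-one | CC(=O)C1=C(O)C(C)=C(O)C(C)(C)C1=O | intermediate
12 | 2-acetyl-3-hydroxy-5-methoxy-4,6,6-trimethylcyclohexa-2,4-dien-1-one | COC1=C(C)C(O)=C(C(C)=O)C(=O)C1(C)C | intermediate
13 | 2-acetyl-2-chloro-5-methoxy-4,6,6-trimethylcyclohex-4-ene-1,3-dione (racemic at C2) | COC1=C(C)C(=O)C(Cl)(C(C)=O)C(=O)C1(C)C | intermediate
14 | 2-chloro-5-methoxy-4,6,6-trimethylcyclohex-4-ene-1,3-dione | COC1=C(C)C(=O)C(Cl)C(=O)C1(C)C | intermediate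
15 | 5-methoxy-4,6,6-trimethylcyclohex-4-ene-1,3-dione | COC1=C(C)C(=O)CC(=O)C1(C)C | intermediate
16 | 3-chloro-5-methoxy-4,6,6-trimethylcyclohexa-2,4-dien-1-one | COC1=C(C)C(Cl)=CC(=O)C1(C)C | intermediate
17 | potassium alkoxide of 8 | CC(C)=CCCC1=C[C@@H]([O-])[C@@H]2C[C@H]1C2(C)C.[K+] | intermediate
18 | allyl enol ether of ring A, oxygen on the CMe2-bridge face | CC(C)=CCCC1=C[C@@H](OC3=CC(=O)C(C)(C)C(OC)=C3C)[C@@H]2C[C@H]1C2(C)C | intermediate
19 | 2-pinenyl ring A dione with quaternary pinene C4 | COC1=C(C)C(=O)C(C(=O)C1(C)C)[C@@]2(CCC=C(C)C)C=C[C@@H]3C[C@H]2C3(C)C | intermediate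
20 | dispiro diene with isopropenyl group and pinene ring alkene | COC1=C(C)C(=O)[C@@]2(C(=O)C1(C)C)[C@@H](C(C)=C)CC[C@@]21C=C[C@@H]2C[C@H]1C2(C)C | intermediate
21 | CNP0307059.1 | COC1=C(C)C(=O)[C@@]2(C(=O)C1(C)C)[C@@H](C(C)C)CC[C@@]21CC[C@@H]2C[C@H]1C2(C)C | target

**Step count and risks**

Total step count: 15. Longest linear sequence: 10 steps (steps 6 to 15, from 9 to 21); the pinane branch (1 to 8, steps 1 to 5) joins at step 12.

Steps most likely to fail:

1. Step 13. The allylic C–O bond may ionise, or the shift may stall against the bridge methyl, before the sigmatropic bond formation; the allyl cation would then lose a proton or recombine on the open face and the chirality transfer would be lost. The fallback sets out from 18. Its dienone carbonyl is reduced with i-Bu2AlH (CH2Cl2, −78 °C) to the dienol F1, which is silylated at once (TBSOTf, 2,6-lutidine) to the silyl ether F2. The migrating terminus is now an electron-rich dienol ether with a poor leaving group, so the Claisen shift should run near 100 °C with the same suprafacial transfer and give the β-silyloxy ketone F3. Bu4NF should free the hydroxy ketone F4, and Dess–Martin oxidation comes back to the route at 19.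

2. Step 14. The planar ring A radical and the chain alkene can meet in four ways, so poor facial selectivity, or slow enolisation of the hindered dione, may give the wrong relative configuration at the ring A spiro carbon or at the CH centre. The fallback sets out from 18. Allylic oxidation of the E-methyl group of the chain (SeO2 cat., t-BuOOH, CH2Cl2) should give the allylic alcohol F5, and ClCO2Me with pyridine the methyl carbonate F6. The Claisen rearrangement of step 13 then gives the dione carbonate F7. An intramolecular allylic alkylation catalysed by zerovalent palladium (Pd2(dba)3, a chiral diphosphine of the trans-1,2-diaminocyclohexane bis(2-diphenylphosphinobenzamide) type, THF) closes ring B 5-exo through an ionic allyl complex, in which the ligand enantiomer can be chosen against the substrate bias, and comes back to the route at 20.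

3. Step 4. The tertiary C4 hydrogen on the bridge face is shielded, so the oxidation may stall and the silyl enol ether may only be hydrolysed back to the saturated ketone. The fallback sets out from 6. Bromination with NBS (THF, −78 °C) should give the α-bromo ketone F8, and Li2CO3 with LiBr in DMF at 120 °C, where bromide exchange lets the C3 bromide reach the anti arrangement to the C4 hydrogen, eliminates HBr and comes back to the route at 7.

**Further compounds**

F1 | step 13 | dienol from 1,2-reduction of the dienone carbonyl of 18 | CC(C)=CCCC1=C[C@@H](OC3=CC(O)C(C)(C)C(OC)=C3C)[C@@H]2C[C@H]1C2(C)C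
F2 | step 13 | tert-butyldimethylsilyl ether of F1 | CC(C)=CCCC1=C[C@@H](OC3=CC(O[Si](C)(C)C(C)(C)C)C(C)(C)C(OC)=C3C)[C@@H]2C[C@H]1C2(C)C
F3 | step 13 | β-silyloxy ketone from Claisen rearrangement of F2 | COC1=C(C)C(=O)C(C(O[Si](C)(C)C(C)(C)C)C1(C)C)[C@@]2(CCC=C(C)C)C=C[C@@H]3C[C@H]2C3(C)C
F4 | step 13 | β-hydroxy ketone from desilylation of F3 | COC1=C(C)C(=O)C(C(O)C1(C)C)[C@@]2(CCC=C(C)C)C=C[C@@H]3C[C@H]2C3(C)C
F5 | step 14 | E allylic alcohol from chain oxidation of 18 | OC/C(C)=C/CCC1=C[C@@H](OC3=CC(=O)C(C)(C)C(OC)=C3C)[C@@H]2C[C@H]1C2(C)C
F6 | step 14 | methyl carbonate of F5 | COC(=O)OC/C(C)=C/CCC1=C[C@@H](OC3=CC(=O)C(C)(C)C(OC)=C3C)[C@@H]2C[C@H]1C2(C)C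
F7 | step 14 | 2-pinenyl ring A dione with allylic methyl carbonate chain | COC1=C(C)C(=O)C(C(=O)C1(C)C)[C@@]2(CC/C=C(C)/COC(=O)OC)C=C[C@@H]3C[C@H]2C3(C)C
F8 | step 4 | 3-bromo-4-(4-methylpent-3-enyl)nopinone | CC(C)=CCC[C@@H]1C(Br)C(=O)[C@@H]2C[C@H]1C2(C)C
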